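**Plan**

- Feature: in the ten-membered ring every oxygen- or ester-bearing carbon lies in the arc C5–C10, while C1–C4 (C15 on C4) form a plain four-carbon arc. Closing C5–C10 gives a cyclohexanol with a vinyl group (C1, C2) on C10 and an isopropenyl group (C4, C3, C15) on C5.
- Retrosynthetic cuts, in order: C8–O acyl, C11=C13, C10–C14, the C4/C5 hydrogens, then C2–C3 (with C5–C10 re-formed, retro-oxy-Cope), C10–C1, C5–C4, the C6, C8 and C9 oxygens, and last C8–C9 and C6–C7 of a cyclohexenone (aldol, Michael).
- Forward order: cyclohexenone ring C5–C10 (Michael/aldol) → C8/C9 oxygens → C5 isopropenyl and C6 oxygen → tetrahydrofuran acetal ring (C6–O–C12) → C10 vinyl carbinol → ring expansion to the ten-membered ring → C4 hydrogenation, C14 ester, C8 ester, α-methylene lactone.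
- Stereochemistry: C7 from the prolinol-ether-catalysed Michael addition; C8 and C9 from hydroxyl-directed epoxidation and trans-diaxial opening; C6 from conjugate borylation anti to C7; C4 from hydrogenation of the E alkene on its open face; C1=C10 geometry from kinetic enolisation of the ten-membered ketone.

Key step: step 16

Remark: locants C1–C15 are those of the germacranolide skeleton of 37 and are kept for all intermediates; β is the face of the ring C5–C10 that carries the C7 side chain (C11), α the opposite face.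
Remark: the acetal carbon C12 of the bicyclic methyl acetal (21–31) and of the lactols (32–34) is carried as an anomeric mixture; it ends as the lactone carbonyl.

**Route**

Step 1
Reactants: 1 methyl 4,4-dimethoxybutanoate
Product: 2 4,4-dimethoxybutanal
Conditions: DIBAL-H, CH2Cl2, −78 °C; MeOH, aq. potassium sodium tartrate
Reagents that add atoms: none
Why: Partial reduction of the ester with DIBAL-H at low temperature stops at the aluminium hemiacetal, which releases the aldehyde on work-up, and the dimethyl acetal is inert.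

Step 2
Reactants: 2 4,4-dimethoxybutanal; 3 but-3-en-2-one
Product: 5 (R)-4-(2,2-dimethoxyethyl)cyclohex-2-en-1-one, via keto aldehyde 4 (not isolated)
Conditions: (R)-2-[methoxy(diphenyl)methyl]pyrrolidine (5 mol%), ethyl 3,4-dihydroxybenzoate (20 mol%), neat, 4 °C; then LiOH·H2O (cat.), i-PrOH, rt
Reagents that add atoms: none
Why: Enamine-mediated Michael addition to the enone, in which the diarylmethyl group of the (R)-catalyst shields one enamine face so that C7 should form as R, followed by intramolecular aldol condensation (organocatalytic Robinson-type annulation to a 4-substituted cyclohexenone).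

Step 3
Reactants: 5 (R)-4-(2,2-dimethoxyethyl)cyclohex-2-en-1-one
Product: 6 (1S,4R)-4-(2,2-dimethoxyethyl)cyclohex-2-en-1-ol (10α-OH)
Conditions: NaBH4, CeCl3·7H2O, MeOH, −78 °C
Reagents that add atoms: none
Why: Luche reduction gives clean 1,2-reduction, and axial hydride delivery to the half-chair with the C7 side chain pseudo-equatorial should place the C10 hydroxyl trans to that side chain.

Step 4
Reactants: 6 trans allylic alcohol
Product: 7 8α,9α-epoxy-10α-ol (epoxide cis to OH, trans to the C7 side chain)
Conditions: mCPBA, NaHCO3, CH2Cl2, 0 °C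
Reagents that add atoms: mCPBA, OOC(=O)c1cccc(Cl)c1
Why: Hydroxyl-directed peracid epoxidation of a cyclohex-2-enol delivers oxygen on the face of the C10 hydroxyl, which is also the face remote from the C7 side chain, so both elements set the α-epoxide.

Step 5
Reactants: 7 epoxy alcohol
Product: 8 10-O-(2-methoxypropan-2-yl) epoxy ether
Conditions: 2-methoxypropene, PPTS (cat.), CH2Cl2, 0 °C; Et3N
Reagents that add atoms: 2-methoxypropene, COC(C)=C
Why: Acid-catalysed addition of the alcohol to the enol ether gives a mixed acetal that is stable to alkoxide, cannot migrate to the neighbouring oxygen in the next step and adds no stereocentre.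

Step 6
Reactants: 8 epoxy ether
Product: 9 8β-(4-methoxybenzyloxy)-9α-hydroxy-10α-(2-methoxypropan-2-yloxy) cyclohexane
Conditions: 4-methoxybenzyl alcohol (excess), NaH (0.5 equiv), DMF, 80 °C
Reagents that add atoms: 4-methoxybenzyl alcohol, COc1ccc(CO)cc1
Why: SN2 (trans-diaxial) opening of the epoxide by the alkoxide should occur at C8, the carbon remote from the C10 oxygen, through the half-chair that keeps the C7 side chain and the C10 ether equatorial; inversion gives 8β-O (cis to the side chain) and leaves 9α-OH.

Step 7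
Reactants: 9 C9 alcohol
Product: 10 9α-methoxymethyl ether
Conditions: MOMCl, i-Pr2NEt, Bu4NI (cat.), CH2Cl2, 0 → 40 °C
Reagents that add atoms: chloromethyl methyl ether, COCCl
Why: Alkylation of the hindered secondary alcohol with the chloromethyl ether under amine base (standard MOM ether formation), excess base protecting the acid-labile mixed acetal.

Step 8
Reactants: 10 fully protected triol
Product: 11 10α-alcohol (8β-OPMB, 9α-OMOM)
Conditions: PPTS (cat.), MeOH, 0 °C → rt
Reagents that add atoms: none
Why: Acid-catalysed transacetalisation in methanol removes the very labile 2-methoxypropan-2-yl group while the formaldehyde acetal, the PMB ether and the dimethyl acetal (degenerate exchange) remain.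

Step 9
Reactants: 11 C10 alcohol
Product: 12 C10 ketone (7β-(2,2-dimethoxyethyl), 8β-OPMB, 9α-OMOM)
Conditions: triacetoxyperiodinane (DMP), NaHCO3, CH2Cl2, rt
Reagents that add atoms: none
Why: Hypervalent-iodine oxidation of the secondary alcohol under buffered, non-basic conditions avoids epimerisation at C9 and β-elimination of the C8 ether.

Step 10
Reactants: 12 C10 ketone
Product: 15 C5=C6 enone (8β-OPMB, 9α-OMOM), via lithium enolate 13 (not isolated), via silyl enol ether 14 (not isolated)
Conditions: LDA, THF, −78 °C; TMSCl; then Pd(OAc)2 (1.1 equiv), MeCN, rt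
Reagents that add atoms: none
Why: Saegusa–Ito oxidation, in which kinetic deprotonation takes the C5 methylene and not the alkoxy-bearing C9, and the palladium enolate loses the C6 hydride to give the enone.

Step 11
Reactants: 15 enone
Product: 16 5-iodo enone
Conditions: I2, pyridine/CH2Cl2, 0 °C → rt
Reagents that add atoms: iodine, II
Why: α-Iodination of a cyclic enone by conjugate addition of pyridine, iodination of the enolate and elimination, under base too weak to expel the C8 ether.

Step 12
Reactants: 16 5-iodo enone; 17 tributyl(prop-1-en-2-yl)stannane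
Product: 18 5-isopropenyl enone
Conditions: PdCl2(PhCN)2 (5 mol%), AsPh3, CuI (10 mol%), NMP, rt
Reagents that add atoms: none
Why: Stille coupling of an α-iodo enone with an alkenylstannane under neutral, arsine- and copper-accelerated conditions, so no base is present to trigger elimination and aromatisation.

Step 13
Reactants: 18 5-isopropenyl enone
Product: 20 6α-hydroxy-5β-isopropenyl ketone, via boronate 19 (not isolated)
Conditions: B2pin2, CuCl (5 mol%), Xantphos (5 mol%), NaOt-Bu (10 mol%), MeOH (2 equiv), THF, rt; then NaBO3·4H2O, THF/H2O, rt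
Reagents that add atoms: sodium perborate, [Na+].[O-]OB=O
Why: Copper-catalysed conjugate borylation should place boron on C6 anti to the C7 side chain, stereoretentive C–B oxidation gives the 6α-alcohol, and the epimerisable C5 is expected to settle with isopropenyl trans to the C6 substituent.

Step 14
Reactants: 20 6α-hydroxy ketone
Product: 21 trans-fused bicyclic methyl acetal ketone (C6–O–C12(OMe)–C11–C7 ring; 5β-isopropenyl, 8β-OPMB, 9α-OMOM)
Conditions: PPTS (cat.), 4 Å MS, CH2Cl2, rt
Reagents that add atoms: none
Why: Intramolecular transacetalisation (5-exo attack of the C6 hydroxyl on the oxocarbenium ion) protects O6 and C12 together and locks the chair with the C5, C6 and C7 substituents equatorial, in which an axial isopropenyl would clash with the axial C9 ether.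

Step 15
Reactants: 21 bicyclic ketone; 22 vinylmagnesium bromide
Product: 23 10β-hydroxy-10α-vinyl-5β-isopropenyl bicyclic acetal (oxy-Cope precursor)
Conditions: CeCl3 (anhydrous), THF, −78 °C; aq. NH4Cl
Reagents that add atoms: none
Why: 1,2-Addition of the weakly basic organocerium reagent to the enolisable β-alkoxy ketone; the axial β-face approach is blocked by the syn-axial C8 ether, so vinyl should enter equatorially (10α) and end trans to the isopropenyl group.

Step 16
Reactants: 23 1-vinyl-2-isopropenyl cyclohexanol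
Product: 25 (4E)-cyclodec-4-en-10-one fused to the methyl acetal (8-OPMB, 9-OMOM), via potassium enolate 24 (not isolated)
Conditions: KH, 18-crown-6, THF, 0 °C → rt; aq. NH4Cl, −78 °C
Reagents that add atoms: none
Why: Deprotonation gives the C10 potassium alkoxide, which triggers a concerted anionic oxy-Cope [3,3] shift of the 1,5-diene C2=C1–C10–C5–C4=C3: C2–C3 forms while C5–C10 breaks, so the six-membered ring C5–C10 becomes the ten-membered ring C1–C10. The closest known reaction is the anionic oxy-Cope ring expansion of trans-1,2-dialkenylcyclohexanols to (E)-cyclodec-5-enones. The ten-membered ring arises by this four-carbon ring expansion through a chair six-centre transition state, the C2–C3 bond joining the two alkene termini held gauche on the cyclohexane. No stereocentre is created: C6–C9 are spectators, and C4=C5 should be E because the ring bond C5–C6 is equatorial in the chair. The step needs chair over boat and [3,3] over [1,3] shift or fragmentation; the trans-fused acetal locks vinyl and isopropenyl both equatorial, and only ethers flank the alkoxide. The enolate is protonated cold so that the β-alkoxy ketone is not left in base.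

Step 17
Reactants: 25 cyclodecenone
Product: 26 (4S)-4,5-dihydro ketone
Conditions: H2 (1 atm), [Ir(cod)(PCy3)(py)]PF6 (5 mol%), CH2Cl2, 0 °C
Reagents that add atoms: none
Why: Homogeneous hydrogenation guided by the allylic acetal oxygen on C6; with the C6 hydrogen eclipsing the C4 methyl group (allylic 1,3-strain) the ring chain covers one face of the E alkene and hydrogen should add on the open, oxygen-bearing face, giving 4S.

Step 18
Reactants: 26 saturated ketone
Product: 28 C1=C10 enol triflate (C2 and C9 cis), via potassium enolate 27 (not isolated)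
Conditions: KHMDS, THF, −78 °C; then PhNTf2
Reagents that add atoms: N-phenylbis(trifluoromethanesulfonyl)imide, O=S(=O)(N(c1ccccc1)S(=O)(=O)C(F)(F)F)C(F)(F)F
Why: Kinetic deprotonation should take the C1 methylene rather than the alkoxy-substituted C9, the ten-membered ring favours the cis ring alkene, and O-sulfonylation of the enolate fixes it as the enol triflate.

Step 19
Reactants: 28 enol triflate
Product: 29 C14 methyl ester (1(10)E enoate)
Conditions: Pd(PPh3)4 (5 mol%), CO (1 atm), MeOH, Et3N, DMF, 60 °C
Reagents that add atoms: carbon monoxide, [C-]#[O+]; methanol, CO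
Why: Palladium-catalysed methoxycarbonylation of an enol triflate (oxidative addition to zerovalent palladium, CO insertion, methanolysis) proceeds with retention of alkene geometry.

Step 20
Reactants: 29 PMB-protected enoate
Product: 30 C8 alcohol
Conditions: DDQ, CH2Cl2/pH 7 buffer, 0 °C
Reagents that add atoms: none
Why: Oxidative cleavage of the PMB ether by DDQ in wet, buffered dichloromethane leaves the MOM ether, the cyclic acetal and the enoate untouched.

Step 21
Reactants: 30 C8 alcohol
Product: 31 C8 3-methylbutanoate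
Conditions: 3-methylbutanoic anhydride, DMAP (cat.), Et3N, CH2Cl2, rt
Reagents that add atoms: 3-methylbutanoic anhydride, CC(C)CC(=O)OC(=O)CC(C)C
Why: DMAP-catalysed acylation of the only free hydroxyl installs the ester after all strongly basic and organometallic steps.

Step 22
Reactants: 31 methyl acetal
Product: 32 lactol (C12 hemiacetal on O6)
Conditions: AcOH/THF/H2O (3:1:1), 40 °C
Reagents that add atoms: water, O
Why: Mild aqueous acid hydrolyses the 2-methoxytetrahydrofuran acetal faster than the formaldehyde acetal on C9 or either ester.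

Step 23
Reactants: 32 lactol
Product: 34 α-methylene lactol (C11=C13), via Mannich base 33 (not isolated)
Conditions: Me2N=CH2 I, Et3N, CH2Cl2, rt
Reagents that add atoms: dimethylmethylideneammonium iodide, C=[N+](C)C.[I-]
Why: Mannich reaction at C11 of the ring-opened γ-hydroxy aldehyde and β-elimination of dimethylamine (α-methylenation of an aldehyde), after which the enal recloses to the lactol since 5-endo oxa-Michael closure is disfavoured.

Step 24
Reactants: 34 α-methylene lactol
Product: 35 9-O-MOM α-methylene-γ-lactone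
Conditions: MnO2 (excess), CH2Cl2, rt
Reagents that add atoms: none
Why: MnO2 oxidises the allylic hemiacetal to the lactone and leaves saturated centres and esters alone.

Step 25
Reactants: 35 MOM ether
Product: 37 CNP0544142.1 (4S,6R,7S,8S,9S,1(10)E), via bromomethyl ether 36 (not isolated)
Conditions: Me2BBr, CH2Cl2, −78 °C; then aq. NaHCO3, THF
Reagents that add atoms: none
Why: Bromoborane cleavage of the MOM ether at low temperature (boron on the acetal oxygen, bromide attack) and hydrolysis of the bromomethyl ether should be tolerated by the two esters, the enoate and the α-methylene lactone.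

**Compound list**

1 | methyl 4,4-dimethoxybutanoate | COC(=O)CCC(OC)OC | starting material
2 | 4,4-dimethoxybutanal | O=CCCC(OC)OC | intermediate
3 | but-3-en-2-one (methyl vinyl ketone) | CC(=O)C=C | starting material
4 | (R)-2-(2,2-dimethoxyethyl)-5-oxohexanal | O=C[C@@H](CC(OC)OC)CCC(C)=O | intermediate (not isolated)
5 | (R)-4-(2,2-dimethoxyethyl)cyclohex-2-en-1-one (C10 ketone, C8=C9) | O=C1C=C[C@@H](CC(OC)OC)CC1 | intermediate
6 | (1S,4R)-4-(2,2-dimethoxyethyl)cyclohex-2-en-1-ol (10α-OH) | O[C@@H]1C=C[C@@H](CC(OC)OC)CC1 | intermediate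
7 | 8α,9α-epoxy-10α-ol, epoxide cis to OH and trans to the C7 side chain | O[C@@H]1[C@@H]2O[C@@H]2[C@@H](CC(OC)OC)CC1 | intermediate
8 | 10-O-(2-methoxypropan-2-yl) ether of 7 | COC(C)(C)O[C@@H]1[C@@H]2O[C@@H]2[C@@H](CC(OC)OC)CC1 | intermediate
9 | 8β-(4-methoxybenzyloxy)-9α-hydroxy-10α-(2-methoxypropan-2-yloxy) cyclohexane, 7β side chain | COC(C)(C)O[C@@H]1[C@H](O)[C@@H](OCc2ccc(OC)cc2)[C@@H](CC(OC)OC)CC1 | intermediate
10 | 9α-methoxymethyl ether of 9 | COC(C)(C)O[C@@H]1[C@H](OCOC)[C@@H](OCc2ccc(OC)cc2)[C@@H](CC(OC)OC)CC1 | intermediate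
11 | 10α-alcohol, 8β-OPMB, 9α-OMOM | O[C@@H]1[C@H](OCOC)[C@@H](OCc2ccc(OC)cc2)[C@@H](CC(OC)OC)CC1 | intermediate
12 | C10 ketone, 7β-(2,2-dimethoxyethyl), 8β-OPMB, 9α-OMOM | O=C1[C@H](OCOC)[C@@H](OCc2ccc(OC)cc2)[C@@H](CC(OC)OC)CC1 | intermediate
13 | lithium C5(10)-enolate of 12 | [Li+].[O-]C1=CC[C@H](CC(OC)OC)[C@H](OCc2ccc(OC)cc2)[C@H]1OCOC | intermediate (not isolated)
14 | trimethylsilyl enol ether of 12 (C5=C10) | C[Si](C)(C)OC1=CC[C@H](CC(OC)OC)[C@H](OCc2ccc(OC)cc2)[C@H]1OCOC | intermediate (not isolated)
15 | C5=C6 enone, 8β-OPMB, 9α-OMOM | O=C1C=C[C@H](CC(OC)OC)[C@H](OCc2ccc(OC)cc2)[C@H]1OCOC | intermediate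
16 | 5-iodo enone | O=C1C(I)=C[C@H](CC(OC)OC)[C@H](OCc2ccc(OC)cc2)[C@H]1OCOC | intermediate
17 | tributyl(prop-1-en-2-yl)stannane | CCCC[Sn](CCCC)(CCCC)C(C)=C | starting material
18 | 5-isopropenyl enone | O=C1C(C(C)=C)=C[C@H](CC(OC)OC)[C@H](OCc2ccc(OC)cc2)[C@H]1OCOC | intermediate
19 | 6α-(pinacolboryl)-5β-isopropenyl ketone | O=C1[C@H](C(C)=C)[C@@H](B2OC(C)(C)C(C)(C)O2)[C@H](CC(OC)OC)[C@H](OCc3ccc(OC)cc3)[C@H]1OCOC | intermediate (not isolated)
20 | 6α-hydroxy-5β-isopropenyl ketone | O=C1[C@H](C(C)=C)[C@@H](O)[C@H](CC(OC)OC)[C@H](OCc2ccc(OC)cc2)[C@H]1OCOC | intermediate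
21 | trans-fused bicyclic methyl acetal ketone (O6–C12 acetal, C12 anomers), 5β-isopropenyl, 8β-OPMB, 9α-OMOM | O=C1[C@H](C(C)=C)[C@H]2OC(OC)C[C@@H]2[C@H](OCc3ccc(OC)cc3)[C@H]1OCOC | intermediate
22 | vinylmagnesium bromide | C=C[Mg]Br | starting material
23 | 10β-hydroxy-10α-vinyl-5β-isopropenyl bicyclic acetal (oxy-Cope precursor) | C=C[C@@]1(O)[C@H](C(C)=C)[C@H]2OC(OC)C[C@@H]2[C@H](OCc3ccc(OC)cc3)[C@H]1OCOC | intermediate
24 | potassium C1(10)-enolate of 25 | [K+].[O-]/C1=C\CC/C(C)=C/[C@H]2OC(OC)C[C@@H]2[C@H](OCc3ccc(OC)cc3)[C@H]1OCOC | intermediate (not isolated)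
25 | (4E)-cyclodec-4-en-10-one fused to the methyl acetal, 8-OPMB, 9-OMOM (oxy-Cope product) | O=C1CCC/C(C)=C/[C@H]2OC(OC)C[C@@H]2[C@H](OCc3ccc(OC)cc3)[C@H]1OCOC | intermediate
26 | (4S)-4,5-dihydro ketone | O=C1CCC[C@H](C)C[C@H]2OC(OC)C[C@@H]2[C@H](OCc3ccc(OC)cc3)[C@H]1OCOC | intermediate
27 | potassium C1(10)-enolate of 26 (C2, C9 cis) | [K+].[O-]/C1=C/CC[C@H](C)C[C@H]2OC(OC)C[C@@H]2[C@H](OCc3ccc(OC)cc3)[C@H]1OCOC | intermediate (not isolated)
28 | C1=C10 enol triflate (C2, C9 cis) | O=S(=O)(O/C1=C/CC[C@H](C)C[C@H]2OC(OC)C[C@@H]2[C@H](OCc3ccc(OC)cc3)[C@H]1OCOC)C(F)(F)F | intermediate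
29 | C14 methyl ester, 8-OPMB, 9-OMOM, methyl acetal | COC(=O)/C1=C/CC[C@H](C)C[C@H]2OC(OC)C[C@@H]2[C@H](OCc3ccc(OC)cc3)[C@H]1OCOC | intermediate
30 | C8 alcohol | COC(=O)/C1=C/CC[C@H](C)C[C@H]2OC(OC)C[C@@H]2[C@H](O)[C@H]1OCOC | intermediate
31 | C8 3-methylbutanoate, methyl acetal | COC(=O)/C1=C/CC[C@H](C)C[C@H]2OC(OC)C[C@@H]2[C@H](OC(=O)CC(C)C)[C@H]1OCOC | intermediate
32 | lactol (C12 hemiacetal, anomers) | COC(=O)/C1=C/CC[C@H](C)C[C@H]2OC(O)C[C@@H]2[C@H](OC(=O)CC(C)C)[C@H]1OCOC | intermediate
33 | 11-(dimethylaminomethyl) lactol (Mannich base) | COC(=O)/C1=C/CC[C@H](C)C[C@H]2OC(O)C(CN(C)C)[C@@H]2[C@H](OC(=O)CC(C)C)[C@H]1OCOC | intermediate (not isolated)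
34 | α-methylene lactol (C11=C13) | COC(=O)/C1=C/CC[C@H](C)C[C@H]2OC(O)C(=C)[C@@H]2[C@H](OC(=O)CC(C)C)[C@H]1OCOC | intermediate
35 | 9-O-MOM α-methylene-γ-lactone | COC(=O)/C1=C/CC[C@H](C)C[C@H]2OC(=O)C(=C)[C@@H]2[C@H](OC(=O)CC(C)C)[C@H]1OCOC | intermediate
36 | 9-O-bromomethyl ether | COC(=O)/C1=C/CC[C@H](C)C[C@H]2OC(=O)C(=C)[C@@H]2[C@H](OC(=O)CC(C)C)[C@H]1OCBr | intermediate (not isolated)
37 | CNP0544142.1, (4S,6R,7S,8S,9S,1(10)E) | C=C1C(=O)O[C@@H]2C[C@@H](C)CC/C=C(/C(=O)OC)[C@H](O)[C@@H](OC(=O)CC(C)C)[C@@H]12 | target

**Count and risks**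

Total step count: 25. Longest linear sequence: 25 steps (1 → 37); the route is fully linear.

Step 13. The boryl-copper species may add slowly or with poor facial selectivity to the hindered cross-conjugated dienone, the basic medium may expel the C8 ether and lead to aromatisation, and C5 may end as an epimer mixture. Fallback: setting out from 18, nucleophilic epoxidation (t-BuOOH, DBU, CH2Cl2, 0 °C) anti to the C7 side chain would give the 5α,6α-epoxy ketone F1. SmI2 in THF/MeOH at −90 °C would then cleave the Cα–O bond, and protonation of the samarium enolate would bring the route back at 20.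

Step 17. The ten-membered ring may populate a second conformer and expose the other alkene face, or the acidic iridium hydride may set off transannular cyclisation of the enone onto the ketone. Fallback: setting out from 20, O6 is kept as a silyl ether instead of being tied into the acetal, so that a free hydroxyl can direct the reduction. TBSOTf/2,6-lutidine would give the silyl ether F2, vinylcerium addition the carbinol F3, and KH/18-crown-6 the cyclodecenone F4. Buffered fluoride (TBAF, AcOH) would free the allylic C6 alcohol F5, hydrogenation with the same iridium catalyst under hydroxyl direction would give the 4S hydroxy ketone F6, and PPTS would close the methyl acetal and return the route at 26.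

Step 18. Enolisation may occur toward C9, with loss of the C8 ether, or may give the ring-trans enolate and so the wrong enoate geometry. Fallback: setting out from 26, condensation with 2,4,6-triisopropylbenzenesulfonyl hydrazide would give the hydrazone F7. A Shapiro reaction (n-BuLi, THF/TMEDA, −78 → 0 °C) would form the C1=C10 vinyllithium on the methylene side with the cis ring alkene, and methyl chloroformate would trap it to bring the route back at 29 without the triflate.

Further compounds
F1 | step 13 | 5α,6α-epoxy-5-isopropenyl ketone | O=C1[C@@]2(C(C)=C)O[C@H]2[C@H](CC(OC)OC)[C@H](OCc3ccc(OC)cc3)[C@H]1OCOC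
F2 | step 17 | 6α-O-TBS ether of 20 | O=C1[C@H](C(C)=C)[C@@H](O[Si](C)(C)C(C)(C)C)[C@H](CC(OC)OC)[C@H](OCc2ccc(OC)cc2)[C@H]1OCOC
F3 | step 17 | 10β-hydroxy-10α-vinyl carbinol from F2 | C=C[C@@]1(O)[C@H](C(C)=C)[C@@H](O[Si](C)(C)C(C)(C)C)[C@H](CC(OC)OC)[C@H](OCc2ccc(OC)cc2)[C@H]1OCOC
F4 | step 17 | (4E)-cyclodec-4-en-10-one with 6-OTBS and open dimethyl acetal | O=C1CCC/C(C)=C/[C@@H](O[Si](C)(C)C(C)(C)C)[C@H](CC(OC)OC)[C@H](OCc2ccc(OC)cc2)[C@H]1OCOC
F5 | step 17 | (4E)-6-hydroxy cyclodecenone | O=C1CCC/C(C)=C/[C@@H](O)[C@H](CC(OC)OC)[C@H](OCc2ccc(OC)cc2)[C@H]1OCOC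
F6 | step 17 | (4S)-6-hydroxy cyclodecanone | O=C1CCC[C@H](C)C[C@@H](O)[C@H](CC(OC)OC)[C@H](OCc2ccc(OC)cc2)[C@H]1OCOC
F7 | step 18 | 2,4,6-triisopropylbenzenesulfonyl hydrazone of 26 | CC(C)c1cc(C(C)C)c(S(=O)(=O)NN=C2CCC[C@H](C)C[C@H]3OC(OC)C[C@@H]3[C@H](OCc4ccc(OC)cc4)[C@H]2OCOC)c(C(C)C)c1
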